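An easy step first: I count how much incoming ligand sits on the exchanged complexes at the end of a run.

| flask | starting complex | incoming ligand | remark | time |
|---|---|---|---|---|
| delta | 0.21 M | 0.199 M | run made earlier |  |
| theta | 0.21 M | 0.28 M | run made earlier |  |
| gamma | 0.21 M | 0.44 M | run made earlier |  |
| zeta | 0.10 M | 0.199 M | run made earlier |  |
| north | 0.21 M (fed, over 30 min) | 0.199 M | all else is in the flask from the start; the feed brings no volume worth counting | 50 min |
| north-east | 0.21 M | 0.199 M (fed, over 8.0 min) | all else is in the flask from the start; the feed brings no volume worth counting | 50 min |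
| south | 0.21 M (in portions, 4, over 30 min) | 0.199 M | first portion at the start, last at 30 min | 50 min |
| west | 0.21 M | 0.199 M | everything together at the start | 50 min |
| east | 0.21 M | 0.199 M (fed, over 30 min) | all else is in the flask from the start; the feed brings no volume worth counting | 50 min |

| run | time / min | complex with two exchanged / % | complex with one exchanged / % |
|---|---|---|---|
| delta | 4.00 | 4.3 | 30.6 |
| delta | 6.00 | 3.9 | 33.2 |
| delta | 12.0 | 1.0 | 35.9 |
| delta | 20.0 | 0.7 | 36.4 |
| delta | 30.0 | 3.1 | 38.8 |
| delta | 50.0 | 2.8 | 37.8 |
| theta | 5.00 | 6.3 | 36.6 |
| theta | 10.0 | 3.2 | 41.0 |
| theta | 15.0 | 4.9 | 42.4 |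
| theta | 20.0 | 3.6 | 43.9 |
| theta | 25.0 | 2.7 | 44.6 |
| theta | 30.0 | 2.0 | 43.5 |
| gamma | 2.00 | 7.3 | 31.5 |
| gamma | 6.00 | 4.6 | 45.0 |
| gamma | 10.0 | 5.9 | 48.4 |
| gamma | 15.0 | 3.7 | 47.0 |
| gamma | 25.0 | 4.3 | 48.8 |
| gamma | 30.0 | 5.5 | 49.3 |
| zeta | 2.50 | 5.4 | 27.3 |
| zeta | 5.00 | 7.4 | 33.7 |
| zeta | 8.00 | 7.3 | 38.2 |
| zeta | 15.0 | 7.4 | 42.5 |
| zeta | 30.0 | 5.7 | 46.7 |

(scatter of a reading: 1 percentage point)



- the flask that comes out highest in amount of complex with two exchanged, in percent of the starting complex charged, or "all alike" when all lie within 1.5 percentage points (north / north-east / south / west / east / all alike)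
- complex with two exchanged at the end, in percent of the starting complex charged, north
- complex with two exchanged at the end, in percent of the starting complex charged, north-east
- complex with two exchanged at the end, in percent of the starting complex charged, south
- complex with two exchanged at the end, in percent of the starting complex charged, west
- complex with two exchanged at the end, in percent of the starting complex charged, east

Complex with one exchanged holds one ligand and complex with two exchanged holds two. In delta at 50.0 min the count gives 45.8% of the charged ligand. I call this part the capture share, a selectivity of the ligand between the complex and whatever else takes it. Delta reads close to half, and I hold the other runs against that even split.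

Gamma holds twice the starting complex of zeta and twice the ligand. Yet their shares read 28.8% and 29.2%, about the same. So I read the share as following [incoming ligand]/[starting complex]. That fits a loss of ligand with itself racing capture on the starting complex.

Now the ladder of times. On the fastest rung, delta has 81.0% of its final complex with one exchanged by 4.00 min. The feeds come next: the quick one takes 8.0 min and the slow one 30 min, both longer than that. So ligand fed into a full charge of starting complex should be used about as it arrives, at a low ratio and a high share. Feeding the starting complex instead puts the ratio high at the start. On the slowest rung, delta hardly moves, reading 38.8% at 30.0 min and 37.8% at 50.0 min, within the scatter. My order is therefore east, north-east, west, south, north, with west near the delta reading of 2.8%.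

The forecast differs. It says all alike, with 2.3% in west and the same in the others, since “all reach the same equilibrium”.

The flasks give 7.07% in east, 4.40% in north-east, 2.34% in west, 1.56% in south and 0.784% in north, so east comes out highest.

    starting complex + incoming ligand ⇌ leaving ligand + complex with one exchanged (K = 6.20, k = 2.01 L mol⁻¹ min⁻¹)
    complex with one exchanged + incoming ligand ⇌ leaving ligand + complex with two exchanged (K = 0.388, k = 3.41 L mol⁻¹ min⁻¹)
    leaving ligand → by-product carried off (k = 0.0984 min⁻¹)
    2 incoming ligand → homo dimer (k = 2.74 L mol⁻¹ min⁻¹)

At 50.0 min the capture share is 71.8% in east, above delta's 45.8%, and 12.6% in north, below it. In north, half of the turnover to homo dimer is done by 0.715 min and half of the first exchange by 8.51 min, which is 11.9 times later, and homo dimer ends at 0.0266 M in east against 0.0870 M in north.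

The data were computed for an exercise, and the scatter is random.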